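**Retrosynthetic overview**
1. 31 ⇐ triol 28 (three angelates put on last) ⇐ acetonide ketone 27.
2. Key disconnection C-1–C-2: the cyclohexanone is closed last by intramolecular hydroacylation of aldehyde 24. The enabling feature is the cyclobutane C-4–C-5–C-11–C-10, which holds the C-11 formyl and C-4 isopropenyl groups 1,3-cis on the face opposite the seven-membered ring, within bonding distance.
3. 7,8,9-Triol: hydroxyl-directed epoxidation of the C-9 allylic alcohol (C-7=C-8), then benzoate opening at C-7.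
4. Cyclobutane: Wolff ring contraction of bicyclo[4.2.1]nonenone 15 (C-10 shifts from C-1 to C-11). The seven-membered ring is made before it by ring-closing metathesis across the cis-2,4 arms of cyclopentanone 14.
5. 14 from 2-methylcyclopentenone 1 by asymmetric conjugate addition/hydroxymethylation, asymmetric vinylation, Saegusa–Ito oxidation and conjugate reverse prenylation. Ring order: five-membered (bought) → seven → four (by contraction of the five) → six.

Key step: step 15

Remark: late compounds use longipinane numbering (C-1 ketone carbon, C-3 bears Me-12, C-6 bears two methyls, C-10 bears Me-15; cyclobutane = C-4, C-5, C-11, C-10), which in 19–25 corresponds to bicyclo[4.1.1]octane C-8 (= C-4), C-6 (= C-5), C-7 (= C-11) and C-1 (= C-10); the ligand antipodes in steps 1 and 3 are taken to be those that give the configurations drawn.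

Step 1
Reactants: 1 2-methylcyclopent-2-en-1-one; 2 isopropenylmagnesium bromide; 3 formaldehyde
Product: 5 (2S,3R)-2-(hydroxymethyl)-2-methyl-3-(prop-1-en-2-yl)cyclopentan-1-one, via magnesium enolate 4 (not isolated)
Conditions: Cu(OTf)2 (3 mol %), chiral imidazolinium salt (NHC precursor, 4 mol %), Et2O, −30 °C; then CH2O (gas), −78 → 0 °C; aq. NH4Cl
Reagents that add atoms: isopropenylmagnesium bromide, C=C(C)[Mg]Br; formaldehyde, C=O
Why: Copper-catalysed asymmetric conjugate addition of the alkenyl Grignard reagent sets the (3R) centre and gives enolate 4 regiospecifically, and its aldol reaction with formaldehyde should occur anti to the new substituent, so the quaternary carbon carries CH2OH trans to isopropenyl (conjugate addition/enolate trapping).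

Step 2
Reactants: 5 (2S,3R)-2-(hydroxymethyl)-2-methyl-3-(prop-1-en-2-yl)cyclopentan-1-one
Product: 6 (1S,5R)-1-methyl-2-oxo-5-(prop-1-en-2-yl)cyclopentane-1-carbaldehyde
Conditions: (Pr4N)RuO4 (5 mol %), NMO, 4 Å MS, CH2Cl2, rt
Reagents that add atoms: none
Why: Ley–Griffith oxidation of the neopentyl primary alcohol to the non-enolisable β-keto aldehyde under neutral conditions that leave the alkene and both stereocentres untouched.

Step 3
Reactants: 6 (1S,5R)-1-methyl-2-oxo-5-(prop-1-en-2-yl)cyclopentane-1-carbaldehyde; 7 vinylmagnesium bromide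
Product: 9 (2S,3R)-2-[(1R)-1-hydroxyprop-2-en-1-yl]-2-methyl-3-(prop-1-en-2-yl)cyclopentan-1-one, via divinylzinc 8 (not isolated)
Conditions: 7, ZnCl2, Et2O/dioxane, 0 °C (gives Zn(CH=CH2)2); then 6, (+)-MIB (10 mol %), toluene, 0 °C; aq. NH4Cl
Reagents that add atoms: vinylmagnesium bromide, C=C[Mg]Br; zinc chloride, Cl[Zn]Cl (zinc of 8 only)
Why: Amino-alcohol-catalysed enantioselective addition of the alkenylzinc reagent to the aldehyde (reagent control; the MIB antipode that directs Re-face attack, (+)-MIB by analogy with dialkylzinc additions) should set the (R)-carbinol that becomes C-9, the ketone being inert to organozinc reagents.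

Step 4
Reactants: 9 (2S,3R)-2-[(1R)-1-hydroxyprop-2-en-1-yl]-2-methyl-3-(prop-1-en-2-yl)cyclopentan-1-one
Product: 10 (2S,3R)-2-[(1R)-1-(tert-butyldimethylsilyloxy)prop-2-en-1-yl]-2-methyl-3-(prop-1-en-2-yl)cyclopentan-1-one
Conditions: TBSOTf, 2,6-lutidine, CH2Cl2, −78 °C
Reagents that add atoms: tert-butyldimethylsilyl trifluoromethanesulfonate, CC(C)(C)[Si](C)(C)OS(=O)(=O)C(F)(F)F
Why: Silylation of the hindered secondary alcohol with the silyl triflate at low temperature, where the ketone is not enolised.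

Step 5
Reactants: 10 (2S,3R)-2-[(1R)-1-(tert-butyldimethylsilyloxy)prop-2-en-1-yl]-2-methyl-3-(prop-1-en-2-yl)cyclopentan-1-one
Product: 12 (4R,5S)-5-[(1R)-1-(tert-butyldimethylsilyloxy)prop-2-en-1-yl]-5-methyl-4-(prop-1-en-2-yl)cyclopent-2-en-1-one, via silyl enol ether 11 (not isolated)
Conditions: LDA, TMSCl, THF, −78 °C; then Pd(OAc)2 (10 mol %), O2 (1 atm), DMSO, 50 °C
Reagents that add atoms: chlorotrimethylsilane, C[Si](C)(C)Cl (silyl group of 11 only)
Why: Saegusa–Ito oxidation: deprotonation can occur only at the ring CH2 next to the carbonyl (the other α-carbon is quaternary), and palladium diacetate dehydrosilylates enol silane 11 to the enone.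

Step 6
Reactants: 12 (4R,5S)-5-[(1R)-1-(tert-butyldimethylsilyloxy)prop-2-en-1-yl]-5-methyl-4-(prop-1-en-2-yl)cyclopent-2-en-1-one; 13 trimethyl(3-methylbut-2-en-1-yl)silane
Product: 14 (2S,3R,4R)-2-[(1R)-1-(tert-butyldimethylsilyloxy)prop-2-en-1-yl]-2-methyl-4-(2-methylbut-3-en-2-yl)-3-(prop-1-en-2-yl)cyclopentan-1-one
Conditions: TiCl4, CH2Cl2, −78 °C; aq. NaHCO3
Reagents that add atoms: trimethyl(3-methylbut-2-en-1-yl)silane, CC(C)=CC[Si](C)(C)C
Why: Hosomi–Sakurai conjugate allylation: the TiCl4-activated enone is attacked by the γ-carbon of the prenylsilane on the face anti to the adjacent isopropenyl group, which installs the quaternary CMe2–vinyl arm cis to the silyloxyallyl arm (1,3-cis on the ring).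

Step 7
Reactants: 14 (2S,3R,4R)-2-[(1R)-1-(tert-butyldimethylsilyloxy)prop-2-en-1-yl]-2-methyl-4-(2-methylbut-3-en-2-yl)-3-(prop-1-en-2-yl)cyclopentan-1-one
Product: 15 5-(tert-butyldimethylsilyloxy)-2,2,6-trimethyl-9-(prop-1-en-2-yl)bicyclo[4.2.1]non-3-en-7-one (5-silyloxy on the side of the C7–C8 bridge; 9-isopropenyl anti to the C2–C5 bridge)
Conditions: second-generation Grubbs catalyst (10 mol %), toluene, 80 °C
Reagents that add atoms: none
Why: Ring-closing metathesis of the two monosubstituted vinyl groups (loss of ethene) bridges the cis-1,3 arms to the cycloheptene; closure onto the isopropenyl group would need a trans-fused bicyclo[3.3.0]octene and is not expected.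

Step 8
Reactants: 15 5-(tert-butyldimethylsilyloxy)-2,2,6-trimethyl-9-(prop-1-en-2-yl)bicyclo[4.2.1]non-3-en-7-one
Product: 17 5-(tert-butyldimethylsilyloxy)-8-diazo-2,2,6-trimethyl-9-(prop-1-en-2-yl)bicyclo[4.2.1]non-3-en-7-one, via trifluoroacetyl ketone 16 (not isolated)
Conditions: LiHMDS, CF3CO2CH2CF3, THF, −78 °C; then 4-acetamidobenzenesulfonyl azide, Et3N, MeCN, rt
Reagents that add atoms: 2,2,2-trifluoroethyl trifluoroacetate, O=C(OCC(F)(F)F)C(F)(F)F (trifluoroacetyl group of 16 only); 4-acetamidobenzenesulfonyl azide, CC(=O)Nc1ccc(cc1)S(=O)(=O)N=[N+]=[N-] (the two diazo nitrogens)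
Why: Deacylative Regitz-type diazo transfer: the single enolisable position is trifluoroacetylated (16) and the activated ketone then exchanges the acyl group for the diazo group on reaction with the sulfonyl azide.

Step 9
Reactants: 17 5-(tert-butyldimethylsilyloxy)-8-diazo-2,2,6-trimethyl-9-(prop-1-en-2-yl)bicyclo[4.2.1]non-3-en-7-one
Product: 19 2-(tert-butyldimethylsilyloxy)-N-methoxy-N,1,5,5-tetramethyl-8-(prop-1-en-2-yl)bicyclo[4.1.1]oct-3-ene-7-carboxamide (drawn with 7-carboxamide and 8-isopropenyl cis), via ketene 18 (not isolated)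
Conditions: hν (λ > 300 nm), MeNH(OMe), THF, 0 °C
Reagents that add atoms: N,O-dimethylhydroxylamine, CNOC
Why: Photochemical Wolff rearrangement: loss of N2 with 1,2-shift of the quaternary bridgehead carbon (retention) contracts the cyclopentanone to the cyclobutane and ketene 18 is trapped as the Weinreb amide; the new α-centre is epimerisable and either epimer is usable because step 15 equilibrates it.

Step 10
Reactants: 19 2-(tert-butyldimethylsilyloxy)-N-methoxy-N,1,5,5-tetramethyl-8-(prop-1-en-2-yl)bicyclo[4.1.1]oct-3-ene-7-carboxamide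
Product: 20 2-hydroxy-N-methoxy-N,1,5,5-tetramethyl-8-(prop-1-en-2-yl)bicyclo[4.1.1]oct-3-ene-7-carboxamide (2-OH on the C7 side of the seven-membered ring)
Conditions: HF·pyridine, THF, 0 °C → rt
Reagents that add atoms: none
Why: Fluoride-mediated cleavage of the silyl ether frees the allylic alcohol needed to direct the epoxidation.

Step 11
Reactants: 20 2-hydroxy-N-methoxy-N,1,5,5-tetramethyl-8-(prop-1-en-2-yl)bicyclo[4.1.1]oct-3-ene-7-carboxamide
Product: 21 3,4-epoxy-2-hydroxy-N-methoxy-N,1,5,5-tetramethyl-8-(prop-1-en-2-yl)bicyclo[4.1.1]octane-7-carboxamide (epoxide cis to 2-OH)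
Conditions: VO(acac)2 (5 mol %), t-BuOOH, CH2Cl2, 0 °C → rt
Reagents that add atoms: tert-butyl hydroperoxide, CC(C)(C)OO (one oxygen)
Why: Hydroxyl-directed epoxidation: the vanadium alkoxide delivers oxygen to the neighbouring double bond on the face of the hydroxyl group (syn epoxy alcohol) and should leave the isolated isopropenyl group alone.

Step 12
Reactants: 21 3,4-epoxy-2-hydroxy-N-methoxy-N,1,5,5-tetramethyl-8-(prop-1-en-2-yl)bicyclo[4.1.1]octane-7-carboxamide
Product: 22 4-(benzoyloxy)-2,3-dihydroxy-N-methoxy-N,1,5,5-tetramethyl-8-(prop-1-en-2-yl)bicyclo[4.1.1]octane-7-carboxamide (2-OH and 3-OH cis on the C7 side; 4-benzoate trans to 3-OH on the C8 side)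
Conditions: Ti(OiPr)4, PhCO2H, CH2Cl2, rt
Reagents that add atoms: benzoic acid, OC(=O)c1ccccc1
Why: Titanium-mediated opening of the 2,3-epoxy alcohol by benzoate at the epoxide carbon remote from the carbinol (bicyclo C-4, future C-7) with inversion, which places that oxygen trans to the retained C-3 oxygen while the C-2 and C-3 oxygens (future O-9 and O-8) stay cis.

Step 13
Reactants: 22 4-(benzoyloxy)-2,3-dihydroxy-N-methoxy-N,1,5,5-tetramethyl-8-(prop-1-en-2-yl)bicyclo[4.1.1]octane-7-carboxamide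
Product: 23 4-(benzoyloxy)-2,3-(isopropylidenedioxy)-N-methoxy-N,1,5,5-tetramethyl-8-(prop-1-en-2-yl)bicyclo[4.1.1]octane-7-carboxamide
Conditions: 2,2-dimethoxypropane, camphorsulfonic acid (cat.), CH2Cl2, rt
Reagents that add atoms: 2,2-dimethoxypropane, COC(C)(C)OC
Why: Acid-catalysed transacetalisation ties the cis-2,3-diol into a dioxolane, which keeps these hydroxyls away from the aldehyde generated next.

Step 14
Reactants: 23 4-(benzoyloxy)-2,3-(isopropylidenedioxy)-N-methoxy-N,1,5,5-tetramethyl-8-(prop-1-en-2-yl)bicyclo[4.1.1]octane-7-carboxamide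
Product: 24 4-hydroxy-2,3-(isopropylidenedioxy)-1,5,5-trimethyl-8-(prop-1-en-2-yl)bicyclo[4.1.1]octane-7-carbaldehyde (drawn with 7-CHO and 8-isopropenyl cis)
Conditions: DIBAL-H (excess), CH2Cl2, −78 °C; aq. potassium sodium tartrate
Reagents that add atoms: none
Why: DIBAL-H reduces the Weinreb amide to the chelated hemiaminal, which gives the aldehyde on work-up, and at the same time cleaves the benzoate to the free C-4 alcohol.

Step 15
Reactants: 24 4-hydroxy-2,3-(isopropylidenedioxy)-1,5,5-trimethyl-8-(prop-1-en-2-yl)bicyclo[4.1.1]octane-7-carbaldehyde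
Product: 27 (3R,4S,5S,7S,8R,9S,10R,11R)-7-hydroxy-8,9-(isopropylidenedioxy)longipinan-1-one, via aldimine 25 (not isolated), via ketimine 26 (not isolated)
Conditions: RhCl(PPh3)3 (10 mol %), 2-amino-3-picoline (50 mol %), PhCO2H (10 mol %), toluene, 130 °C (sealed tube); then wet silica gel
Reagents that add atoms: 2-amino-3-picoline, Cc1cccnc1N (in 25 and 26 only; released again)
Why: Proposed new method: the formyl group condenses with 2-amino-3-picoline to aldimine 25, whose C–H bond adds to monovalent rhodium to give a pyridine-chelated iminoacyl rhodium hydride (trivalent rhodium) that cannot lose CO; the isopropenyl group, held 1,3-diaxial to it on the cyclobutane, inserts into Rh–H with hydride to C-3 and rhodium to the terminal CH2, and C-1–C-2 reductive elimination followed by hydrolysis of ketimine 26 releases the ketone and the amine. The closest known reactions are the chelation-assisted intermolecular hydroacylation of 1-alkenes through 2-aminopicoline aldimines and the cationic-rhodium cyclisation of 4-substituted pent-4-enals to 3-substituted cyclopentanones; new here is the intramolecular closure of a six-membered ring onto a 1,1-disubstituted alkene. The cyclohexanone ring (C-1, C-2, C-3, C-4, C-10, C-11; equally C-1 to C-5 with C-11) closes in the 6-endo-trig mode, the 5-exo mode being excluded because it would need a tertiary alkylrhodium and a bicyclo[2.1.1]hexanone. C-3 is the only new stereocentre: hydride is delivered from rhodium inside the forming ring while the bulky rhodium-bound CH2 sits on the open C-5–H flank and the small vinylic methyl points toward the C-10 methyl, so that after ring closure the C-3 methyl lies on the C-5 side, anti to the C-10 bridge. The step needs formyl and isopropenyl cis on the cyclobutane, which is secured because aldimine and enamine equilibrate at C-11 and only the cis epimer can cyclise; no other alkene is present, the C-7=C-8 bond having been oxidised beforehand.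

Step 16
Reactants: 27 (3R,4S,5S,7S,8R,9S,10R,11R)-7-hydroxy-8,9-(isopropylidenedioxy)longipinan-1-one
Product: 28 (3R,4S,5S,7S,8R,9S,10R,11R)-7,8,9-trihydroxylongipinan-1-one
Conditions: AcOH/H2O (4:1), 50 °C
Reagents that add atoms: none
Why: Acid hydrolysis of the acetonide (acetal cleavage) liberates the 7,8,9-triol without affecting the ketone.

Step 17
Reactants: 28 (3R,4S,5S,7S,8R,9S,10R,11R)-7,8,9-trihydroxylongipinan-1-one; 29 angelic acid
Product: 31 (3R,4S,5S,7S,8R,9S,10R,11R)-7,8,9-tris{[(2Z)-2-methylbut-2-enoyl]oxy}longipinan-1-one (CNP0138097.1), via mixed anhydride 30 (not isolated)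
Conditions: 29, 2,4,6-trichlorobenzoyl chloride, Et3N, toluene, rt (gives 30); then 28, toluene, 90 °C
Reagents that add atoms: angelic acid, C/C=C(/C)C(=O)O (three acyl groups); 2,4,6-trichlorobenzoyl chloride, O=C(Cl)c1c(Cl)cc(Cl)cc1Cl (in 30 only)
Why: Yamaguchi-type acylation through mixed anhydride 30, run without a nucleophilic amine catalyst so that the (Z)-enoate is not isomerised to tiglate; heating should drive the triple esterification of the hindered triol.

**Compound list**
1 | 2-methylcyclopent-2-en-1-one | CC1=CCCC1=O | starting material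
2 | isopropenylmagnesium bromide | C=C(C)[Mg]Br | starting material
3 | formaldehyde | C=O | starting material
4 | bromomagnesium (3R)-2-methyl-3-(prop-1-en-2-yl)cyclopent-1-en-1-olate | Br[Mg]OC1=C(C)[C@@H](C(C)=C)CC1 | intermediate
5 | (2S,3R)-2-(hydroxymethyl)-2-methyl-3-(prop-1-en-2-yl)cyclopentan-1-one | O=C1CC[C@H](C(C)=C)[C@@]1(C)CO | intermediate
6 | (1S,5R)-1-methyl-2-oxo-5-(prop-1-en-2-yl)cyclopentane-1-carbaldehyde | O=C1CC[C@H](C(C)=C)[C@@]1(C)C=O | intermediate
7 | vinylmagnesium bromide | C=C[Mg]Br | starting material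
8 | divinylzinc | C=C[Zn]C=C | intermediate
9 | (2S,3R)-2-[(1R)-1-hydroxyprop-2-en-1-yl]-2-methyl-3-(prop-1-en-2-yl)cyclopentan-1-one | O=C1CC[C@H](C(C)=C)[C@@]1(C)[C@H](O)C=C | intermediate
10 | (2S,3R)-2-[(1R)-1-(tert-butyldimethylsilyloxy)prop-2-en-1-yl]-2-methyl-3-(prop-1-en-2-yl)cyclopentan-1-one | O=C1CC[C@H](C(C)=C)[C@@]1(C)[C@H](O[Si](C)(C)C(C)(C)C)C=C | intermediate
11 | trimethylsilyl enol ether of 10 (enol double bond toward the ring CH2) | C[Si](C)(C)OC1=CC[C@H](C(C)=C)[C@@]1(C)[C@H](O[Si](C)(C)C(C)(C)C)C=C | intermediate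
12 | (4R,5S)-5-[(1R)-1-(tert-butyldimethylsilyloxy)prop-2-en-1-yl]-5-methyl-4-(prop-1-en-2-yl)cyclopent-2-en-1-one | O=C1C=C[C@H](C(C)=C)[C@@]1(C)[C@H](O[Si](C)(C)C(C)(C)C)C=C | intermediate
13 | trimethyl(3-methylbut-2-en-1-yl)silane | CC(C)=CC[Si](C)(C)C | starting material
14 | (2S,3R,4R)-2-[(1R)-1-(tert-butyldimethylsilyloxy)prop-2-en-1-yl]-2-methyl-4-(2-methylbut-3-en-2-yl)-3-(prop-1-en-2-yl)cyclopentan-1-one | O=C1C[C@@H](C(C)(C)C=C)[C@H](C(C)=C)[C@@]1(C)[C@H](O[Si](C)(C)C(C)(C)C)C=C | intermediate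
15 | 5-(tert-butyldimethylsilyloxy)-2,2,6-trimethyl-9-(prop-1-en-2-yl)bicyclo[4.2.1]non-3-en-7-one (5-silyloxy toward the C7–C8 bridge; isopropenyl anti to the C2–C5 bridge) | CC1(C)C=C[C@@H](O[Si](C)(C)C(C)(C)C)[C@@]2(C)C(=O)C[C@@H]1[C@@H]2C(C)=C | intermediate
16 | 8-(trifluoroacetyl) derivative of 15 (keto/enol mixture at C-8) | CC1(C)C=C[C@@H](O[Si](C)(C)C(C)(C)C)[C@@]2(C)C(=O)C(C(=O)C(F)(F)F)[C@@H]1[C@@H]2C(C)=C | intermediate
17 | 5-(tert-butyldimethylsilyloxy)-8-diazo-2,2,6-trimethyl-9-(prop-1-en-2-yl)bicyclo[4.2.1]non-3-en-7-one | CC1(C)C=C[C@@H](O[Si](C)(C)C(C)(C)C)[C@@]2(C)C(=O)C(=[N+]=[N-])[C@@H]1[C@@H]2C(C)=C | intermediate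
18 | [2-(tert-butyldimethylsilyloxy)-1,5,5-trimethyl-8-(prop-1-en-2-yl)bicyclo[4.1.1]oct-3-en-7-ylidene]methanone (ketene) | CC1(C)C=C[C@@H](O[Si](C)(C)C(C)(C)C)[C@@]2(C)C(=C=O)[C@@H]1[C@@H]2C(C)=C | intermediate
19 | 2-(tert-butyldimethylsilyloxy)-N-methoxy-N,1,5,5-tetramethyl-8-(prop-1-en-2-yl)bicyclo[4.1.1]oct-3-ene-7-carboxamide (7-carboxamide and 8-isopropenyl cis, both anti to the C2–C5 bridge; 2-silyloxy on the C7 side) | CC1(C)C=C[C@@H](O[Si](C)(C)C(C)(C)C)[C@@]2(C)[C@H](C(=O)N(C)OC)[C@@H]1[C@@H]2C(C)=C | intermediate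
20 | 2-hydroxy-N-methoxy-N,1,5,5-tetramethyl-8-(prop-1-en-2-yl)bicyclo[4.1.1]oct-3-ene-7-carboxamide | CC1(C)C=C[C@@H](O)[C@@]2(C)[C@H](C(=O)N(C)OC)[C@@H]1[C@@H]2C(C)=C | intermediate
21 | 3,4-epoxy-2-hydroxy-N-methoxy-N,1,5,5-tetramethyl-8-(prop-1-en-2-yl)bicyclo[4.1.1]octane-7-carboxamide (epoxide cis to 2-OH) | CC1(C)[C@H]3O[C@H]3[C@@H](O)[C@@]2(C)[C@H](C(=O)N(C)OC)[C@@H]1[C@@H]2C(C)=C | intermediate
22 | 4-(benzoyloxy)-2,3-dihydroxy-N-methoxy-N,1,5,5-tetramethyl-8-(prop-1-en-2-yl)bicyclo[4.1.1]octane-7-carboxamide (2,3-cis; 3,4-trans) | CC1(C)[C@H](OC(=O)c3ccccc3)[C@@H](O)[C@@H](O)[C@@]2(C)[C@H](C(=O)N(C)OC)[C@@H]1[C@@H]2C(C)=C | intermediate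
23 | 4-(benzoyloxy)-2,3-(isopropylidenedioxy)-N-methoxy-N,1,5,5-tetramethyl-8-(prop-1-en-2-yl)bicyclo[4.1.1]octane-7-carboxamide | CC1(C)[C@H](OC(=O)c3ccccc3)[C@H]4OC(C)(C)O[C@H]4[C@@]2(C)[C@H](C(=O)N(C)OC)[C@@H]1[C@@H]2C(C)=C | intermediate
24 | 4-hydroxy-2,3-(isopropylidenedioxy)-1,5,5-trimethyl-8-(prop-1-en-2-yl)bicyclo[4.1.1]octane-7-carbaldehyde (7-CHO and 8-isopropenyl cis) | CC1(C)[C@H](O)[C@H]4OC(C)(C)O[C@H]4[C@@]2(C)[C@H](C=O)[C@@H]1[C@@H]2C(C)=C | intermediate
25 | (E)-N-(3-methylpyridin-2-yl)aldimine of 24 | CC1(C)[C@H](O)[C@H]4OC(C)(C)O[C@H]4[C@@]2(C)[C@H](/C=N/c3ncccc3C)[C@@H]1[C@@H]2C(C)=C | intermediate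
26 | N-(3-methylpyridin-2-yl)ketimine of 27 (aryl group toward C-2) | CC1(C)O[C@@H]2[C@@H](O)C(C)(C)[C@H]3[C@@H]4[C@H](C)C/C(=N\c5ncccc5C)[C@H]3[C@]4(C)[C@@H]2O1 | intermediate
27 | (3R,4S,5S,7S,8R,9S,10R,11R)-7-hydroxy-8,9-(isopropylidenedioxy)longipinan-1-one | CC1(C)O[C@@H]2[C@@H](O)C(C)(C)[C@H]3[C@@H]4[C@H](C)CC(=O)[C@H]3[C@]4(C)[C@@H]2O1 | intermediate
28 | (3R,4S,5S,7S,8R,9S,10R,11R)-7,8,9-trihydroxylongipinan-1-one | O[C@@H]1[C@@H](O)C(C)(C)[C@H]2[C@@H]3[C@H](C)CC(=O)[C@H]2[C@]3(C)[C@@H]1O | intermediate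
29 | angelic acid, (2Z)-2-methylbut-2-enoic acid | C/C=C(/C)C(=O)O | starting material
30 | angelic 2,4,6-trichlorobenzoic anhydride | C/C=C(/C)C(=O)OC(=O)c1c(Cl)cc(Cl)cc1Cl | intermediate
31 | (3R,4S,5S,7S,8R,9S,10R,11R)-7,8,9-tris{[(2Z)-2-methylbut-2-enoyl]oxy}longipinan-1-one (O-8 and O-9 cis, O-7 trans to O-8; Me-12 anti to the C-10 bridge) | C/C=C(/C)C(=O)O[C@@H]1[C@@H](OC(=O)/C(C)=C\C)C(C)(C)[C@H]2[C@@H]3[C@H](C)CC(=O)[C@H]2[C@]3(C)[C@@H]1OC(=O)/C(C)=C\C | target

Total step count: 17. Longest linear sequence: 17 steps (from 1).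

**Steps most likely to fail**

Step 15 (proposed new method). Formation of the seven-membered rhodacycle and its reductive elimination may be too slow, so that double-bond migration of the isopropenyl group or unproductive imine chemistry takes over. The fallback sets out from 24 and comes back at 27, using known reactions only. Lemieux–Johnson cleavage (OsO4 cat., NaIO4, 2,6-lutidine, dioxane/H2O) of the isopropenyl group, the only alkene present, would give the keto aldehyde F1. Base-mediated intramolecular aldol condensation (KOH, MeOH) of the methyl ketone enolate with the C-11 formyl group forms the same C-1–C-2 bond and gives the 12-nor enone F2, with its carbonyl at C-3; the formyl centre epimerises under the base and only the cis arrangement can close. Wharton transposition follows: H2O2/NaOH to the epoxy ketone F3, then N2H4·H2O/AcOH to the allylic alcohol F4. Selective MnO2 oxidation of the allylic alcohol gives the 12-nor-2-en-1-one F5. Conjugate addition of Me2CuLi/TMSCl should then deliver the C-3 methyl from the open C-5 flank, anti to the C-10 methyl bridge, returning to 27.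

Step 17. Acylation of three contiguous, hindered secondary hydroxyls may stall at the di-ester stage, and forcing conditions may isomerise angelate to tiglate. The fallback sets out from 28 and comes back at 31. All three hydroxyls are esterified with the small, non-isomerisable 2-[bis(2,2,2-trifluoroethoxy)phosphoryl]propanoic acid (DCC, DMAP) to give the tris(phosphonate) F6. A threefold Still–Gennari olefination with acetaldehyde (KHMDS, 18-crown-6, THF, −78 °C) then builds each (Z)-2-methylbut-2-enoate on the ester.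

Step 3. Chelation of zinc between the aldehyde and the neighbouring ketone may override the amino-alcohol catalyst and erode facial control, or the zinc alkoxide may trigger retro-Claisen loss of the formyl group. The fallback sets out from 6 and comes back at 9: an asymmetric Nozaki–Hiyama–Kishi vinylation (vinyl bromide, CrCl2, NiCl2 cat., chiral sulfonamide ligand, Et3N, THF). The vinylchromium reagent is aldehyde-selective and non-basic, and its ligand antipode is chosen for the (R)-carbinol.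

**Further compounds**
F1 | step 15 | 8-acetyl-4-hydroxy-2,3-(isopropylidenedioxy)-1,5,5-trimethylbicyclo[4.1.1]octane-7-carbaldehyde (configuration as in 24) | CC1(C)[C@H](O)[C@H]4OC(C)(C)O[C@H]4[C@@]2(C)[C@H](C=O)[C@@H]1[C@@H]2C(C)=O
F2 | step 15 | 7-hydroxy-8,9-(isopropylidenedioxy)-12-norlongipin-1-en-3-one | CC1(C)O[C@@H]2[C@@H](O)C(C)(C)[C@H]3[C@@H]4C(=O)C=C[C@H]3[C@]4(C)[C@@H]2O1
F3 | step 15 | 1,2-epoxy-7-hydroxy-8,9-(isopropylidenedioxy)-12-norlongipinan-3-one (epoxide on the C-5 side) | CC1(C)O[C@@H]2[C@@H](O)C(C)(C)[C@H]3[C@@H]4C(=O)[C@@H]5O[C@@H]5[C@H]3[C@]4(C)[C@@H]2O1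
F4 | step 15 | 8,9-(isopropylidenedioxy)-12-norlongipin-2-ene-1,7-diol (1-OH on the C-5 side) | CC1(C)O[C@@H]2[C@@H](O)C(C)(C)[C@H]3[C@@H]4C=C[C@H](O)[C@H]3[C@]4(C)[C@@H]2O1
F5 | step 15 | 7-hydroxy-8,9-(isopropylidenedioxy)-12-norlongipin-2-en-1-one | CC1(C)O[C@@H]2[C@@H](O)C(C)(C)[C@H]3[C@@H]4C=CC(=O)[C@H]3[C@]4(C)[C@@H]2O1
F6 | step 17 | (3R,4S,5S,7S,8R,9S,10R,11R)-1-oxolongipinane-7,8,9-triyl tris{2-[bis(2,2,2-trifluoroethoxy)phosphoryl]propanoate} (propanoate α-centres as a mixture) | CC(P(=O)(OCC(F)(F)F)OCC(F)(F)F)C(=O)O[C@@H]1[C@@H](OC(=O)C(C)P(=O)(OCC(F)(F)F)OCC(F)(F)F)C(C)(C)[C@H]2[C@@H]3[C@H](C)CC(=O)[C@H]2[C@]3(C)[C@@H]1OC(=O)C(C)P(=O)(OCC(F)(F)F)OCC(F)(F)F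
F0 | step 3 | none | none
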